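**Retrosynthet­ic overview**

1. Both rings and both stereocentres are disconnected together. The C1–C2 bond of the 14-membered carbocycle and the lactone O–C(=O) bond lead back to an acyclic, stereocentre-free enal/(Z)-2-(bromomethyl)enoate. The forward step is a ligand-controlled catalytic asymmetric Cr allylation–lactonisation, run as the last step instead of a racemic metal-mediated closure.
2. The bromo-enoate comes from a C14 dialdehyde and methyl acrylate: Morita–Baylis–Hillman reaction at the saturated CHO only, then SN2′ bromination.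
3. The dialdehyde comes from a (Z)-selective C7=C8 Wittig reaction of an α-silyloxy ketone with a C6 oxido-ylide, followed by CH2OH → CHO, OSiEt3 → OAc and epoxide → CHO.
4. The ketone comes from (E)-geranylacetone (terminal epoxide = masked C1 aldehyde; α′-oxygenation = C19–O). The ylide comes from 5-chloropent-1-yne (carboalumination/hydroxymethylation sets the (E)-C3=C4 alkene).
5. Ring order: no ring exists before the last step; there the carbocycle closes first (C–C) and the lactone second (O-acylation) in the same flask.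

Assumption: (E)-geranylacetone is bought as the isomerically pure (5E) compound; chain carbons are referred to by cembrane numbers (ring-fusion CH = C1, lactone O–CH = C2, acetoxymethyl on C8).

**Step 1**
Reactants: 1 (5E)-6,10-dimethylundeca-5,9-dien-2-one [(E)-geranylacetone]
Product: 3 (5E)-8-(3,3-dimethyloxiran-2-yl)-6-methyloct-5-en-2-one, via terminal bromohydrin 2 (not isolated)
Conditions: NBS (1.05 equiv), THF–H2O, 0 °C; then K2CO3, MeOH, 23 °C
Reagents that add atoms: water, O
Why: van Tamelen-type bromohydrin formation in aqueous THF favours the exposed terminal trisubstituted alkene of the polyene, and base then closes the bromohydrin by intramolecular Williamson displacement to a racemic epoxide whose stereocentre is deleted in step 8.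

**Step 2**
Reactants: 3 (5E)-8-(3,3-dimethyloxiran-2-yl)-6-methyloct-5-en-2-one
Product: 6 (5E)-8-(3,3-dimethyloxiran-2-yl)-6-methyl-1-(triethylsilyloxy)oct-5-en-2-one, via potassium enolate 4 (not isolated), via potassium α-oxido ketone 5 (not isolated)
Conditions: KHMDS, THF, −78 °C; 2-(phenylsulfonyl)-3-phenyloxaziridine, −78 °C; then TESCl, −78 → 0 °C
Reagents that add atoms: 2-(phenylsulfonyl)-3-phenyloxaziridine, O=S(=O)(N1OC1c1ccccc1)c1ccccc1; chlorotriethylsilane, CC[Si](Cl)(CC)CC
Why: the bulky amide deprotonates the methyl group kinetically, Davis enolate hydroxylation transfers oxygen without touching the alkene or epoxide (no peracid), and the alkoxide is silylated in situ; no stereocentre is formed.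

**Step 3**
Reactants: 7 5-chloropent-1-yne
Product: 10 (2E)-6-chloro-3-methylhex-2-en-1-ol, via alkenyldimethylalane 8 (not isolated), via dimethylaluminium alkoxide 9 (not isolated)
Conditions: Me3Al (2 equiv), Cp2ZrCl2 (20 mol%), CH2Cl2, 0 → 23 °C; then (CH2O)n, THF, 0 → 23 °C; aq. Rochelle salt
Reagents that add atoms: trimethylaluminium, C[Al](C)C; paraformaldehyde (as formaldehyde), C=O
Why: Negishi Zr-catalysed carboalumination adds Me–Al syn across the terminal alkyne with methyl on the internal carbon, so hydroxymethylation of the C–Al bond gives only the (E)-allylic alcohol while the alkyl chloride is inert.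

**Step 4**
Reactants: 10 (2E)-6-chloro-3-methylhex-2-en-1-ol
Product: 12 [(4E)-6-hydroxy-4-methylhex-4-en-1-yl]triphenylphosphonium iodide, via primary iodide 11 (not isolated)
Conditions: NaI, PPh3, MeCN, reflux
Reagents that add atoms: sodium iodide, [Na+].[I-]; triphenylphosphine, c1ccc(cc1)P(c1ccccc1)c1ccccc1
Why: Finkelstein exchange followed by SN2 quaternisation of triphenylphosphine at the primary carbon under neutral conditions leaves the allylic alcohol and the (E)-alkene untouched.

**Step 5**
Reactants: 12 [(4E)-6-hydroxy-4-methylhex-4-en-1-yl]triphenylphosphonium iodide; 6 (5E)-8-(3,3-dimethyloxiran-2-yl)-6-methyl-1-(triethylsilyloxy)oct-5-en-2-one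
Product: 15 (2E,6Z,10E)-13-(3,3-dimethyloxiran-2-yl)-3,11-dimethyl-7-[(triethylsilyloxy)methyl]trideca-2,6,10-trien-1-ol, via oxido ylide 13 (not isolated), via potassium alkoxide 14 (not isolated)
Conditions: 12 (1.3 equiv), KHMDS (2.55 equiv), THF, −78 → 0 °C; then 6, THF–HMPA, −78 → 23 °C; H2O
Reagents that add atoms: none
Why: Still-type (Z)-selective Wittig olefination, in which a salt-free unstabilised ylide adds to an α-silyloxy ketone so that the oxygenated CH2 ends cis to the ylide chain (typically ≥10:1), sets the (Z)-C7=C8 geometry while the remote alkoxide and the epoxide are spectators.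

**Step 6**
Reactants: 15 (2E,6Z,10E)-13-(3,3-dimethyloxiran-2-yl)-3,11-dimethyl-7-[(triethylsilyloxy)methyl]trideca-2,6,10-trien-1-ol
Product: 16 (2E,6Z,10E)-13-(3,3-dimethyloxiran-2-yl)-3,11-dimethyl-7-[(triethylsilyloxy)methyl]trideca-2,6,10-trienal
Conditions: MnO2 (excess), CH2Cl2, 23 °C
Reagents that add atoms: none
Why: MnO2 allylic oxidation converts the only free (primary allylic) alcohol to the enal without E/Z isomerisation and does not touch the silyl ether or epoxide.

**Step 7**
Reactants: 16 (2E,6Z,10E)-13-(3,3-dimethyloxiran-2-yl)-3,11-dimethyl-7-[(triethylsilyloxy)methyl]trideca-2,6,10-trienal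
Product: 18 (2E,6Z,10E)-7-(acetoxymethyl)-13-(3,3-dimethyloxiran-2-yl)-3,11-dimethyltrideca-2,6,10-trienal, via free allylic alcohol 17 (not isolated)
Conditions: TBAF, AcOH, THF, 0 °C; then Ac2O, pyridine, DMAP (cat.), 0 → 23 °C
Reagents that add atoms: acetic anhydride, CC(=O)OC(C)=O
Why: buffered fluoride desilylation followed by acylation in the same flask installs the C19 acetate at a point where no other hydroxyl is present, and enal and epoxide tolerate both stages.

**Step 8**
Reactants: 18 (2E,6Z,10E)-7-(acetoxymethyl)-13-(3,3-dimethyloxiran-2-yl)-3,11-dimethyltrideca-2,6,10-trienal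
Product: 20 (2E,6Z,10E)-7-(acetoxymethyl)-3,11-dimethyltetradeca-2,6,10-trienedial, via vicinal diol 19 (not isolated)
Conditions: H5IO6 (1.2 equiv), THF–H2O, 0 °C
Reagents that add atoms: none
Why: periodic acid hydrolyses the trisubstituted epoxide to the diol and cleaves it (Malaprade cleavage) to the C1 aldehyde and acetone without affecting alkenes, enal or acetate, which removes the racemic stereocentre.

**Step 9**
Reactants: 20 (2E,6Z,10E)-7-(acetoxymethyl)-3,11-dimethyltetradeca-2,6,10-trienedial; 21 methyl acrylate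
Product: 22 methyl (6E,10Z,14E)-10-(acetoxymethyl)-3-hydroxy-6,14-dimethyl-2-methylidene-16-oxohexadeca-6,10,14-trienoate
Conditions: DABCO (1 equiv), methyl acrylate (neat, excess), 23 °C, 4–6 d
Reagents that add atoms: none
Why: in this Morita–Baylis–Hillman reaction the DABCO–acrylate zwitterion adds only to the unhindered saturated aldehyde (the β,β-disubstituted enal is a poor acceptor), and the new carbinol centre is racemic and is erased in step 10.

**Step 10**
Reactants: 22 methyl (6E,10Z,14E)-10-(acetoxymethyl)-3-hydroxy-6,14-dimethyl-2-methylidene-16-oxohexadeca-6,10,14-trienoate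
Product: 23 methyl (2Z,6E,10Z,14E)-10-(acetoxymethyl)-2-(bromomethyl)-6,14-dimethyl-16-oxohexadeca-2,6,10,14-tetraenoate
Conditions: NBS, Me2S, CH2Cl2, 0 → 23 °C
Reagents that add atoms: N-bromosuccinimide, BrN1C(=O)CCC1=O
Why: Corey–Kim-type activation of the allylic alcohol as an alkoxysulfonium salt and SN2′ attack of bromide give the thermodynamically preferred (Z)-2-(bromomethyl)enoate (chain cis to CH2Br), and enal and acetate are inert.

**Step 11**
Reactants: 23 methyl (2Z,6E,10Z,14E)-10-(acetoxymethyl)-2-(bromomethyl)-6,14-dimethyl-16-oxohexadeca-2,6,10,14-tetraenoate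
Product: 26 [(3aS,6E,10Z,14E,15aS)-6,14-dimethyl-3-methylidene-2-oxo-2,3,3a,4,5,8,9,12,13,15a-decahydrocyclotetradeca[b]furan-10-yl]methyl acetate, via silyl ether 24 (not isolated), via hydroxy ester 25 (not isolated)
Conditions: CrCl2 (20 mol%), tridentate carbazole-bis(oxazoline) ligand L* (24 mol%, the antipode that directs Re-face attack), Mn (3 equiv), TMSCl (2 equiv), Et3N (cat.), THF, 23 added by syringe pump (final 2 mM), 23 °C; then 1 M HCl, THF, 23 °C
Reagents that add atoms: none
Why: Proposed new method: the chiral allyl–Cr(III) species formed from the bromide (turned over by Mn/TMSCl) adds through its γ-carbon (C1) to the tethered enal carbonyl in a closed chair transition state, where the preferred geometry of the 2-(methoxycarbonyl)allyl chromium (chain cis to CH2Cr) gives the syn adduct and the ligand directs attack to the Re face of the aldehyde (C2 = S, hence C1 = S), after which acid removes the silyl group and the cis γ-hydroxy ester lactonises, so that carbocycle, lactone and both stereocentres arise in one operation; the closest known reactions are the intermolecular Cr-catalysed enantioselective Nozaki–Hiyama 2-(alkoxycarbonyl)allylation–lactonisation of aldehydes and the racemic stoichiometric Cr- or Zn-mediated macro-allylations used for cembranolides, while an enantioselective macrocyclising version has no precedent.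

**Compound list**

1 | (5E)-6,10-dimethylundeca-5,9-dien-2-one [(E)-geranylacetone] | CC(=O)CC/C=C(\C)CCC=C(C)C | starting material
2 | terminal bromohydrin: (5E)-9-bromo-10-hydroxy-6,10-dimethylundec-5-en-2-one (racemic) | CC(=O)CC/C=C(\C)CCC(Br)C(C)(C)O | intermediate
3 | (5E)-8-(3,3-dimethyloxiran-2-yl)-6-methyloct-5-en-2-one (racemic epoxide) | CC(=O)CC/C=C(\C)CCC1OC1(C)C | intermediate
4 | potassium enolate: potassium (5E)-8-(3,3-dimethyloxiran-2-yl)-6-methylocta-1,5-dien-2-olate | [K+].[O-]C(=C)CC/C=C(\C)CCC1OC1(C)C | intermediate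
5 | potassium α-oxido ketone: potassium (5E)-8-(3,3-dimethyloxiran-2-yl)-6-methyl-2-oxooct-5-en-1-olate | [K+].[O-]CC(=O)CC/C=C(\C)CCC1OC1(C)C | intermediate
6 | (5E)-8-(3,3-dimethyloxiran-2-yl)-6-methyl-1-(triethylsilyloxy)oct-5-en-2-one | CC[Si](CC)(CC)OCC(=O)CC/C=C(\C)CCC1OC1(C)C | intermediate
7 | 5-chloropent-1-yne | C#CCCCCl | starting material
8 | alkenyldimethylalane: [(1E)-5-chloro-2-methylpent-1-en-1-yl]dimethylalumane | C[Al](C)/C=C(\C)CCCCl | intermediate
9 | dimethylaluminium alkoxide: dimethylaluminium (2E)-6-chloro-3-methylhex-2-en-1-olate | C[Al](C)OC/C=C(\C)CCCCl | intermediate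
10 | (2E)-6-chloro-3-methylhex-2-en-1-ol | OC/C=C(\C)CCCCl | intermediate
11 | primary iodide: (2E)-6-iodo-3-methylhex-2-en-1-ol | OC/C=C(\C)CCCI | intermediate
12 | [(4E)-6-hydroxy-4-methylhex-4-en-1-yl]triphenylphosphonium iodide | OC/C=C(\C)CCC[P+](c1ccccc1)(c1ccccc1)c1ccccc1.[I-] | intermediate
13 | oxido ylide: potassium (2E)-3-methyl-6-(triphenyl-λ5-phosphanylidene)hex-2-en-1-olate | [K+].[O-]C/C=C(\C)CCC=P(c1ccccc1)(c1ccccc1)c1ccccc1 | intermediate
14 | potassium alkoxide: potassium salt of 15 (C2–O−) | [K+].[O-]C/C=C(\C)CC/C=C(\CO[Si](CC)(CC)CC)CC/C=C(\C)CCC1OC1(C)C | intermediate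
15 | (2E,6Z,10E)-13-(3,3-dimethyloxiran-2-yl)-3,11-dimethyl-7-[(triethylsilyloxy)methyl]trideca-2,6,10-trien-1-ol | OC/C=C(\C)CC/C=C(\CO[Si](CC)(CC)CC)CC/C=C(\C)CCC1OC1(C)C | intermediate
16 | (2E,6Z,10E)-13-(3,3-dimethyloxiran-2-yl)-3,11-dimethyl-7-[(triethylsilyloxy)methyl]trideca-2,6,10-trienal | O=C/C=C(\C)CC/C=C(\CO[Si](CC)(CC)CC)CC/C=C(\C)CCC1OC1(C)C | intermediate
17 | free allylic alcohol: (2E,6Z,10E)-13-(3,3-dimethyloxiran-2-yl)-7-(hydroxymethyl)-3,11-dimethyltrideca-2,6,10-trienal | O=C/C=C(\C)CC/C=C(\CO)CC/C=C(\C)CCC1OC1(C)C | intermediate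
18 | (2E,6Z,10E)-7-(acetoxymethyl)-13-(3,3-dimethyloxiran-2-yl)-3,11-dimethyltrideca-2,6,10-trienal | O=C/C=C(\C)CC/C=C(\COC(C)=O)CC/C=C(\C)CCC1OC1(C)C | intermediate
19 | vicinal diol: (2E,6Z,10E)-7-(acetoxymethyl)-14,15-dihydroxy-3,11,15-trimethylhexadeca-2,6,10-trienal | O=C/C=C(\C)CC/C=C(\COC(C)=O)CC/C=C(\C)CCC(O)C(C)(C)O | intermediate
20 | (2E,6Z,10E)-7-(acetoxymethyl)-3,11-dimethyltetradeca-2,6,10-trienedial | O=C/C=C(\C)CC/C=C(\COC(C)=O)CC/C=C(\C)CCC=O | intermediate
21 | methyl acrylate | C=CC(=O)OC | starting material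
22 | methyl (6E,10Z,14E)-10-(acetoxymethyl)-3-hydroxy-6,14-dimethyl-2-methylidene-16-oxohexadeca-6,10,14-trienoate (racemic at C3) | O=C/C=C(\C)CC/C=C(\COC(C)=O)CC/C=C(\C)CCC(O)C(=C)C(=O)OC | intermediate
23 | methyl (2Z,6E,10Z,14E)-10-(acetoxymethyl)-2-(bromomethyl)-6,14-dimethyl-16-oxohexadeca-2,6,10,14-tetraenoate | O=C/C=C(\C)CC/C=C(\COC(C)=O)CC/C=C(\C)CC/C=C(\CBr)C(=O)OC | intermediate
24 | silyl ether: methyl 2-[(1S,2S,3E,7Z,11E)-8-(acetoxymethyl)-4,12-dimethyl-2-(trimethylsilyloxy)cyclotetradeca-3,7,11-trien-1-yl]prop-2-enoate | COC(=O)C(=C)[C@@H]1CC/C(C)=C/CC/C(COC(C)=O)=C/CC/C(C)=C/[C@@H]1O[Si](C)(C)C | intermediate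
25 | hydroxy ester: methyl 2-[(1S,2S,3E,7Z,11E)-8-(acetoxymethyl)-2-hydroxy-4,12-dimethylcyclotetradeca-3,7,11-trien-1-yl]prop-2-enoate | COC(=O)C(=C)[C@@H]1CC/C(C)=C/CC/C(COC(C)=O)=C/CC/C(C)=C/[C@@H]1O | intermediate
26 | [(3aS,6E,10Z,14E,15aS)-6,14-dimethyl-3-methylidene-2-oxo-2,3,3a,4,5,8,9,12,13,15a-decahydrocyclotetradeca[b]furan-10-yl]methyl acetate (cis-fused lactone) | C=C1C(=O)O[C@H]2/C=C(\C)CC/C=C(\COC(C)=O)CC/C=C(\C)CC[C@@H]12 | target

**Step count and risk**

Total steps: 11. Longest linear sequence: 9 steps (steps 1, 2, 5–11 from 1; the same length via steps 3, 4, 5–11 from 7).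

The three steps most likely to fail:

Step 11 (catalytic asymmetric macro-allylation–lactonisation). The risks are oligomerisation at the low concentration needed, slow catalyst turnover, and unproven enantiocontrol in a macrocyclic transition state. The fallback changes from a chromium allyl to a boron allyl with organocatalytic control. It sets out from bromide 23, which is borylated (B2pin2, Pd2(dba)3 cat., toluene, 23 °C) to methyl (2E,6E,10Z,14E)-10-(acetoxymethyl)-6,14-dimethyl-16-oxo-2-[(4,4,5,5-tetramethyl-1,3,2-dioxaborolan-2-yl)methyl]hexadeca-2,6,10,14-tetraenoate F1. This electron-poor allylboronate does not react with its own aldehyde at 23 °C. It is cyclised at 2 mM in toluene with a chiral phosphoric acid (TRIP, 20 mol%, the antipode that activates the Re face) through a chair allylboration in which the chain cis to CH2B gives the syn adduct. The product is the borate ester methyl 2-[(1S,2S,3E,7Z,11E)-8-(acetoxymethyl)-4,12-dimethyl-2-[(4,4,5,5-tetramethyl-1,3,2-dioxaborolan-2-yl)oxy]cyclotetradeca-3,7,11-trien-1-yl]prop-2-enoate F2. Aqueous acid work-up hydrolyses it to hydroxy ester 25, which lactonises, and the route comes back at target 26.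

Step 5 (Z-selective Wittig on an enolisable α-silyloxy ketone). The risks are an eroded Z:E ratio and competing enolisation. The fallback replaces the one-step olefination by a stepwise Horner–Wittig sequence with separation of diastereomers. It sets out from phosphonium salt 12, which is hydrolysed (aq. NaOH, reflux) to [(4E)-6-hydroxy-4-methylhex-4-en-1-yl]diphenylphosphine oxide F3. Its dilithio derivative (n-BuLi, 2 equiv, THF, −78 °C) adds to ketone 6 to give the β-hydroxy phosphine oxides (2E,10E)-6-(diphenylphosphoryl)-13-(3,3-dimethyloxiran-2-yl)-3,11-dimethyl-7-[(triethylsilyloxy)methyl]trideca-2,10-diene-1,7-diol F4. The diastereomers in which Ph2P(O) and OH can become syn-periplanar with the C6 chain and CH2OSiEt3 eclipsed are isolated by chromatography. Stereospecific syn-elimination (NaH, DMF, 50 °C) then gives geometrically pure material, and the route comes back at 15.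

Step 9 (Morita–Baylis–Hillman reaction on the dialdehyde). The risks are a slow reaction with an enolisable aliphatic aldehyde and side reactions of the enal over several days with amine. The fallback replaces amine catalysis by a stoichiometric vinylalumination. It sets out from dialdehyde 20. Methyl propiolate and DIBAL-H/HMPA (THF, 0 °C) give methyl 2-[bis(2-methylpropyl)alumanyl]prop-2-enoate F5. This adds at −78 → 0 °C to the unhindered saturated aldehyde of 20 to give the diisobutylaluminium alkoxide of methyl (6E,10Z,14E)-10-(acetoxymethyl)-3-hydroxy-6,14-dimethyl-2-methylidene-16-oxohexadeca-6,10,14-trienoate F6. Aqueous work-up brings the route back at 22.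

**Further compounds**

F1 | step 11 | methyl (2E,6E,10Z,14E)-10-(acetoxymethyl)-6,14-dimethyl-16-oxo-2-[(4,4,5,5-tetramethyl-1,3,2-dioxaborolan-2-yl)methyl]hexadeca-2,6,10,14-tetraenoate | O=C/C=C(\C)CC/C=C(\COC(C)=O)CC/C=C(\C)CC/C=C(\CB1OC(C)(C)C(C)(C)O1)C(=O)OC
F2 | step 11 | methyl 2-[(1S,2S,3E,7Z,11E)-8-(acetoxymethyl)-4,12-dimethyl-2-[(4,4,5,5-tetramethyl-1,3,2-dioxaborolan-2-yl)oxy]cyclotetradeca-3,7,11-trien-1-yl]prop-2-enoate | COC(=O)C(=C)[C@@H]1CC/C(C)=C/CC/C(COC(C)=O)=C/CC/C(C)=C/[C@@H]1OB2OC(C)(C)C(C)(C)O2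
F3 | step 5 | [(4E)-6-hydroxy-4-methylhex-4-en-1-yl]diphenylphosphine oxide | OC/C=C(\C)CCCP(=O)(c1ccccc1)c1ccccc1
F4 | step 5 | (2E,10E)-6-(diphenylphosphoryl)-13-(3,3-dimethyloxiran-2-yl)-3,11-dimethyl-7-[(triethylsilyloxy)methyl]trideca-2,10-diene-1,7-diol | OC/C=C(\C)CCC(P(=O)(c1ccccc1)c1ccccc1)C(O)(CO[Si](CC)(CC)CC)CC/C=C(\C)CCC1OC1(C)C
F5 | step 9 | methyl 2-[bis(2-methylpropyl)alumanyl]prop-2-enoate | C=C([Al](CC(C)C)CC(C)C)C(=O)OC
F6 | step 9 | diisobutylaluminium alkoxide of methyl (6E,10Z,14E)-10-(acetoxymethyl)-3-hydroxy-6,14-dimethyl-2-methylidene-16-oxohexadeca-6,10,14-trienoate | O=C/C=C(\C)CC/C=C(\COC(C)=O)CC/C=C(\C)CCC(O[Al](CC(C)C)CC(C)C)C(=C)C(=O)OC
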